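(The numbers in the tables come from a simulation from invented constants; the scatter is artificial.)

The violet and red runs cannot share one first-order constant in the free monomer charged: they would then read alike at 15.0 min, yet violet reads 42.1% and red 54.8%, while a reading scatters by 1 percentage point.

| setting | violet | red | midnight | winter |
|---|---|---|---|---|
| free monomer | 6.7 mM | 12 mM | 10 mM | 15 mM |
| protic impurity | 3 mM | 3 mM | 3.00 mM | 3.00 mM |
| initiator | 26 µM | 26 µM | 26 µM | 26 µM |
| remark | run made earlier | run made earlier |  |  |
| time |  |  | 30 min | 30 min |

- violet (time / min: monomer in chains / %): 1.33: 9.5; 2.00: 8.7; 3.00: 14.2; 5.00: 22.1; 10.0: 33.3; 15.0: 42.1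
- red (time / min: monomer in chains / %): 2.50: 14.6; 5.00: 27.4; 8.00: 38.4; 10.0: 43.2; 12.0: 48.4; 15.0: 54.8

(each reading ± 1 percentage point)

- which of the two ends with the longer chains by the average number of monomer units in a chain (living and dead chains, two that joined counted as one) ("neither" if they lie within 10%) (midnight / winter / neither)
- average number of monomer units in a chain (living and dead chains, two that joined counted as one) at the end, midnight
- average number of monomer units in a chain (living and dead chains, two that joined counted as one) at the end, winter

- the average divides the monomer in chains by the number of chains, living and dead together; two radicals that join make one chain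
- what was read earlier has a scatter of 1 percentage point, one standard deviation
- on the list of suspects stand: protic impurity + free monomer -> quenched substrate; free monomer -> decomposition product; initiator -> 2 initiating radical; free monomer + growing radical -> monomer in chains + growing radical; free monomer + initiating radical -> growing radical + monomer in chains; 2 growing radical -> dead chain
- the earlier runs do not show the number of chains; that part of a forecast is a guess

Turn the free monomer first. By hand, let the protic impurity take free monomer one for one, early. What stays for chains is the usable monomer, charged [free monomer] minus charged [protic impurity], 7.00 mM for midnight and 12.0 mM for winter. Hold the two runs against it, as share of usable monomer in chains at 15.0 min: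

violet: usable 3.70 mM, share 76.2%

red: usable 9.00 mM, share 73.1%

Read this way, the gap between the two runs is smaller than in the percentages of the charge.

Turn the time next. By hand, let usable monomer fall pseudo-first-order, so that the constant is ln(1/(1 − share)) over the time:

violet: 0.0958 min⁻¹

red: 0.0875 min⁻¹

Both are readings and carry the scatter of the shares; take their mean, 0.0916 min⁻¹. Your first answer for the monomer in chains was the usable monomer itself; put the time back in and go round once more. At 30 min:

midnight: 6.55 mM

winter: 11.2 mM

The readings show no chain count, so assume equal counts in these two flasks, which share initiator and time. The time factor then cancels, and the length ratio of winter to midnight is the ratio of usable monomer, 1.71. So this reckoning expects winter to end longer, past the margin of 10%, and it commits to that ratio and to no absolute length.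

The forecast, which does give lengths, says winter, with 180 for midnight and 310 for winter, and adds: “The chain count is a guess”.

The flask gives winter, with 1110 for midnight and 1890 for winter.

    protic impurity + free monomer → quenched substrate (k = 5.10 M⁻¹ s⁻¹)
    free monomer → decomposition product (k = 2.90 × 10⁻⁶ s⁻¹)
    initiator → 2 initiating radical (k = 1.40 × 10⁻⁴ s⁻¹)
    free monomer + growing radical → monomer in chains + growing radical, rate k4*[growing radical]*[free monomer] (k = 1.00 × 10⁵ M⁻¹ s⁻¹)
    free monomer + initiating radical → growing radical + monomer in chains (k = 7.10 × 10⁶ M⁻¹ s⁻¹)
    2 growing radical → dead chain (k = 1.70 × 10⁷ M⁻¹ s⁻¹)

That is a ratio of 1.70 against 1.71 from usable monomer, and at 30.0 min dead chain stands at 0.00579 mM in midnight and 0.00579 mM in winter. Now take the neighbour flask, midnight with 2.5 mM of free monomer: its usable monomer is −0.500 mM, below zero. It still ends with 14.3% of its free monomer in chains, at an average length of 91.7, and with 29% of its protic impurity left.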